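**Strategy.** Everything rests on cutting the O1–C5 bond of the fused 2,5-dihydrofuran. O1 also sits on C8 and the C5–O1 bond is allylic to C6=C7, so the five-membered ring unzips on paper to a vinyl oxirane: an epoxide across C7–C8 attached to a C5=C6 cyclohexene. One copper-catalysed 1,3-oxygen shift forms O1–C5, closes the dihydrofuran, moves the alkene to C6=C7 and sets C5 from the epoxide carbon C7, leaving C8 untouched. The precursor is a trans-7,8-epoxy C15 enoate with a C3 silyl ether, built from ketoisophorone. The polyene is then attached by one Wittig coupling with a C15 aldehyde ester.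

Key step: step 7

Assumption: ethyl (2E)-4-(diethoxyphosphoryl)-2-methylbut-2-enoate is taken as a catalogue reagent.
Locants: C1–C11 and O1 follow carotenoid numbering (C1 the CMe2 carbon, C3 the oxygenated CH, C5 the methyl-bearing ring carbon, C6 the ring carbon carrying the chain, C7 and C8 the next chain carbons, C9 the methyl-branched carbon, C11 the terminal carbon of the C15 unit, O1 the furan oxygen). TBS = tert-butyldimethylsilyl.
Structure check: the given precursor, product and target structures are mutually consistent; the precursor is the (7S,8S)-trans-epoxide of the (3S) ring, and C3 and C8 change CIP descriptor along the route without any change in geometry.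
Precursor design: the given precursor is kept, because its trans-oxirane places C8–H, not the C9 branch, against the C5 methyl in the reactive rotamer. Ring expansion is run on the enoate and not on the epoxy ketone, which would be prone to acyl migration under Lewis acid.

**Step 1**
Reactants: 1 ketoisophorone (2,6,6-trimethylcyclohex-2-ene-1,4-dione)
Product: 2 (4R)-4-hydroxy-2,6,6-trimethylcyclohex-2-en-1-one
Conditions: Ru[(R,R)-TsNCHPhCHPhNH](p-cymene) (1 mol %), i-PrOH, rt, no added base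
Reagents that add atoms: none
Why: Noyori asymmetric transfer hydrogenation should reduce only the C4 carbonyl, since the C1 carbonyl is shielded by the C6 gem-dimethyl group and the C2 methyl, and the new C4 stereocentre is set by the (R,R)-ligand, chosen by analogy with aryl ketones (the vinyl arm taking the aryl role) and to be confirmed on the first run.

**Step 2**
Reactants: 2 (4R)-4-hydroxy-2,6,6-trimethylcyclohex-2-en-1-one
Product: 3 (4R)-4-(TBSO)-2,6,6-trimethylcyclohex-2-en-1-one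
Conditions: TBSCl, imidazole, DMF, rt
Reagents that add atoms: tert-butyldimethylsilyl chloride, CC(C)(C)[Si](C)(C)Cl
Why: Imidazole-promoted silylation of an unhindered secondary alcohol is routine and touches no stereocentre.

**Step 3**
Reactants: 3 (4R)-4-(TBSO)-2,6,6-trimethylcyclohex-2-en-1-one
Product: 5 (4S)-4-(TBSO)-2,6,6-trimethylcyclohex-1-en-1-yl trifluoromethanesulfonate, via lithium enolate 4 (not isolated)
Conditions: LiBH(s-Bu)3 (L-Selectride), THF, −78 °C; then PhNTf2, −78 °C to rt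
Reagents that add atoms: N-phenylbis(trifluoromethanesulfonimide), O=S(=O)(N(c1ccccc1)S(=O)(=O)C(F)(F)F)C(F)(F)F; lithium tri-sec-butylborohydride, [Li+].CCC(C)[BH-](C(C)CC)C(C)CC (supplies the lithium of 4)
Why: Conjugate hydride addition to the β-unsubstituted enone, whose carbonyl is blocked by the flanking methyls, gives a single regiodefined enolate that PhNTf2 O-triflates (reductive enolate trapping), the stereocentre being untouched and its descriptor changing from R to S by CIP priority alone.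

**Step 4**
Reactants: 5 (4S)-4-(TBSO)-2,6,6-trimethylcyclohex-1-en-1-yl trifluoromethanesulfonate; 6 methyl vinyl ketone
Product: 7 (3E)-4-[(4S)-4-(TBSO)-2,6,6-trimethylcyclohex-1-en-1-yl]but-3-en-2-one
Conditions: Pd(OAc)2 (5 mol %), PPh3 (10 mol %), Et3N, DMF, 70 °C
Reagents that add atoms: none
Why: Heck coupling, in which the enol triflate adds oxidatively to zerovalent palladium, the enone inserts at its unsubstituted terminus and syn β-hydride elimination gives the (E)-dienone.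

**Step 5**
Reactants: 7 (3E)-4-[(4S)-4-(TBSO)-2,6,6-trimethylcyclohex-1-en-1-yl]but-3-en-2-one
Product: 8 1-[(2R,3S)-3-[(4S)-4-(TBSO)-2,6,6-trimethylcyclohex-1-en-1-yl]oxiran-2-yl]ethan-1-one
Conditions: La(O-i-Pr)3, (S)-BINOL, Ph3As=O (10 mol % each), t-BuOOH, 4 Å MS, THF, rt
Reagents that add atoms: tert-butyl hydroperoxide, CC(C)(C)OO
Why: Catalytic asymmetric Weitz–Scheffer epoxidation attacks only the ketone-conjugated C7=C8 bond and keeps its trans geometry, and both new stereocentres (C7 and C8) are set by the (S)-BINOL lanthanum peroxide, chosen from the (αS,βR) sense that the (R)-ligand shows with simple (E)-enones, the remote C3 centre exerting no bias.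

**Step 6**
Reactants: 8 1-[(2R,3S)-3-[(4S)-4-(TBSO)-2,6,6-trimethylcyclohex-1-en-1-yl]oxiran-2-yl]ethan-1-one; 9 triethyl phosphonoacetate
Product: 11 ethyl (2E)-3-[(2S,3S)-3-[(4S)-4-(TBSO)-2,6,6-trimethylcyclohex-1-en-1-yl]oxiran-2-yl]but-2-enoate, via sodium phosphonoacetate carbanion 10 (not isolated)
Conditions: NaH, THF, 0 °C to rt
Reagents that add atoms: sodium hydride, [Na+].[H-] (supplies the sodium of 10)
Why: Horner–Wadsworth–Emmons olefination of the methyl ketone should favour the (E)-enoate because the oxiranyl arm is larger than methyl, the oxirane is inert to the stabilised carbanion, and any (Z)-isomer is removed by chromatography (C8 changes from R to S by priority only).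

**Step 7**
Reactants: 11 ethyl (2E)-3-[(2S,3S)-3-[(4S)-4-(TBSO)-2,6,6-trimethylcyclohex-1-en-1-yl]oxiran-2-yl]but-2-enoate
Product: 12 ethyl (2E)-3-[(2R,6R,7aR)-6-(TBSO)-4,4,7a-trimethyl-2,4,5,6,7,7a-hexahydro-1-benzofuran-2-yl]but-2-enoate
Conditions: Cu(hfacac)2 (5 mol %), toluene, 110–150 °C, sealed tube
Reagents that add atoms: none
Why: The divalent copper Lewis acid binds the oxirane oxygen and the C7–O bond, allylic to the tetrasubstituted C5=C6 alkene, ionises to a C5–C6–C7 allyl cation (or its sigma-allyl copper equivalent) paired with the copper alkoxide on C8, which recloses at the tertiary terminus C5. The closest known reaction type is the ring expansion of vinyl oxiranes to 2,5-dihydrofurans catalysed by copper bis(hexafluoroacetylacetonate). The dihydrofuran ring (O1, C5, C6, C7, C8) closes by O1–C5 bond formation in a formally 5-endo mode, acceptable because the carbon attacked is an allyl-cation terminus and not a neutral alkene. The one new stereocentre, C5, is controlled by the C7 configuration of the trans-epoxide: the 1,3-shift is suprafacial within the contact ion pair, and in the reactive s-cis C5=C6–C7–C8 rotamer the (7S) oxygen lies on the ring face that carries the equatorial C3 silyloxy group, the face left open by the pseudo-axial C1 methyl, while C8 is not touched. The step needs C7–O to cleave in preference to C8–O, which the electron-poor C9=C10 enoate secures by destabilising a C8 cation while the fully substituted ring alkene stabilises the C7 one. It also needs closure to outrun proton loss and 1,2-shifts, which release of oxirane strain and the non-basic counter-ion favour.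

**Step 8**
Reactants: 12 ethyl (2E)-3-[(2R,6R,7aR)-6-(TBSO)-4,4,7a-trimethyl-2,4,5,6,7,7a-hexahydro-1-benzofuran-2-yl]but-2-enoate
Product: 13 (2E)-3-[(2R,6R,7aR)-6-(TBSO)-4,4,7a-trimethyl-2,4,5,6,7,7a-hexahydro-1-benzofuran-2-yl]but-2-en-1-ol
Conditions: i-Bu2AlH (DIBAL-H), CH2Cl2, −78 °C; aq. Rochelle salt
Reagents that add atoms: none
Why: DIBAL-H reduces the conjugated ester in 1,2-fashion to the allylic alcohol at low temperature and leaves the silyl ether and the cyclic allylic ether alone.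

**Step 9**
Reactants: 13 (2E)-3-[(2R,6R,7aR)-6-(TBSO)-4,4,7a-trimethyl-2,4,5,6,7,7a-hexahydro-1-benzofuran-2-yl]but-2-en-1-ol
Product: 15 [(2E)-3-[(2R,6R,7aR)-6-(TBSO)-4,4,7a-trimethyl-2,4,5,6,7,7a-hexahydro-1-benzofuran-2-yl]but-2-en-1-yl]triphenylphosphonium bromide, via C15 allylic bromide 14 (not isolated)
Conditions: CBr4, PPh3, 2,6-lutidine (cat.), CH2Cl2, 0 °C; then PPh3, rt
Reagents that add atoms: tetrabromomethane, BrC(Br)(Br)Br; triphenylphosphine, c1ccccc1P(c1ccccc1)c1ccccc1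
Why: Appel bromination of the primary allylic alcohol followed by SN2 displacement by triphenylphosphine at the unhindered C11 avoids HBr and so protects the acid-labile, doubly allylic C8–O bond.

**Step 10**
Reactants: 16 (2E,4E,6E)-2,7-dimethylocta-2,4,6-trienedial; 17 ethyl (2E)-4-(diethoxyphosphoryl)-2-methylbut-2-enoate
Product: 19 ethyl (2E,4E,6E,8E,10E)-2,6,11-trimethyl-12-oxododeca-2,4,6,8,10-pentaenoate, via sodium C5-phosphonate carbanion 18 (not isolated)
Conditions: 17, NaHMDS, THF, −78 °C; then added to 16 (3 equiv), −78 to 0 °C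
Reagents that add atoms: sodium bis(trimethylsilyl)amide, [Na+].C[Si](C)(C)[N-][Si](C)(C)C (supplies the sodium of 18)
Why: Horner–Wadsworth–Emmons olefination of one aldehyde of the symmetrical dialdehyde, used in excess to favour mono-olefination, proceeds through the α-carbon of the stabilised allylic phosphonate carbanion and should give the (E)-alkene.

**Step 11**
Reactants: 15 [(2E)-3-[(2R,6R,7aR)-6-(TBSO)-4,4,7a-trimethyl-2,4,5,6,7,7a-hexahydro-1-benzofuran-2-yl]but-2-en-1-yl]triphenylphosphonium bromide; 19 ethyl (2E,4E,6E,8E,10E)-2,6,11-trimethyl-12-oxododeca-2,4,6,8,10-pentaenoate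
Product: 21 ethyl (2E,4E,6E,8E,10E,12E,14E)-15-[(2R,6R,7aR)-6-(TBSO)-4,4,7a-trimethyl-2,4,5,6,7,7a-hexahydro-1-benzofuran-2-yl]-2,6,11-trimethylhexadeca-2,4,6,8,10,12,14-heptaenoate, via C15 phosphorus ylide 20 (not isolated)
Conditions: NaOEt added to 15 + 19, EtOH/CH2Cl2, 0 °C to rt; then heptane, 90 °C, dark
Reagents that add atoms: none
Why: Wittig olefination of the semi-stabilised allylic ylide, generated in the presence of the aldehyde so that it is trapped as it forms, gives the C11=C12 bond as an E/Z mixture that heating should equilibrate to the all-E polyene, as is usual for carotenoid chains.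

**Step 12**
Reactants: 21 ethyl (2E,4E,6E,8E,10E,12E,14E)-15-[(2R,6R,7aR)-6-(TBSO)-4,4,7a-trimethyl-2,4,5,6,7,7a-hexahydro-1-benzofuran-2-yl]-2,6,11-trimethylhexadeca-2,4,6,8,10,12,14-heptaenoate
Product: 22 ethyl (2E,4E,6E,8E,10E,12E,14E)-15-[(2R,6R,7aR)-6-hydroxy-4,4,7a-trimethyl-2,4,5,6,7,7a-hexahydro-1-benzofuran-2-yl]-2,6,11-trimethylhexadeca-2,4,6,8,10,12,14-heptaenoate
Conditions: TBAF, AcOH, THF, rt
Reagents that add atoms: none
Why: Fluoride cleaves the silyl ether, and the acetic acid buffer keeps the medium near neutral so that neither the ester nor the C8 position is disturbed.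

**Step 13**
Reactants: 22 ethyl (2E,4E,6E,8E,10E,12E,14E)-15-[(2R,6R,7aR)-6-hydroxy-4,4,7a-trimethyl-2,4,5,6,7,7a-hexahydro-1-benzofuran-2-yl]-2,6,11-trimethylhexadeca-2,4,6,8,10,12,14-heptaenoate
Product: 23 (2E,4E,6E,8E,10E,12E,14E)-15-[(2R,6R,7aR)-6-hydroxy-4,4,7a-trimethyl-2,4,5,6,7,7a-hexahydro-1-benzofuran-2-yl]-2,6,11-trimethylhexadeca-2,4,6,8,10,12,14-heptaen-1-ol
Conditions: DIBAL-H (excess), CH2Cl2, −78 °C; aq. Rochelle salt
Reagents that add atoms: none
Why: DIBAL-H reduces the conjugated ester to the primary allylic alcohol, one further equivalent being consumed by the free C3 hydroxyl.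

**Step 14**
Reactants: 23 (2E,4E,6E,8E,10E,12E,14E)-15-[(2R,6R,7aR)-6-hydroxy-4,4,7a-trimethyl-2,4,5,6,7,7a-hexahydro-1-benzofuran-2-yl]-2,6,11-trimethylhexadeca-2,4,6,8,10,12,14-heptaen-1-ol
Product: 24 (2E,4E,6E,8E,10E,12E,14E)-15-[(2R,6R,7aR)-6-hydroxy-4,4,7a-trimethyl-2,4,5,6,7,7a-hexahydro-1-benzofuran-2-yl]-2,6,11-trimethylhexadeca-2,4,6,8,10,12,14-heptaenal (target)
Conditions: MnO2 (activated, excess), CH2Cl2, rt, dark
Reagents that add atoms: none
Why: Activated MnO2 oxidises only the polyenylic primary alcohol to the aldehyde and leaves the saturated secondary C3 alcohol untouched.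

**Compound list**

1 | ketoisophorone (2,6,6-trimethylcyclohex-2-ene-1,4-dione) | CC1=CC(=O)CC(C)(C)C1=O | starting material
2 | (4R)-4-hydroxy-2,6,6-trimethylcyclohex-2-en-1-one | O=C1C(C)=C[C@H](O)CC1(C)C | intermediate
3 | (4R)-4-(TBSO)-2,6,6-trimethylcyclohex-2-en-1-one | O=C1C(C)=C[C@H](O[Si](C)(C)C(C)(C)C)CC1(C)C | intermediate
4 | lithium (4S)-4-(TBSO)-2,6,6-trimethylcyclohex-1-en-1-olate (not isolated) | [Li+].[O-]C1=C(C)C[C@H](O[Si](C)(C)C(C)(C)C)CC1(C)C | intermediate
5 | (4S)-4-(TBSO)-2,6,6-trimethylcyclohex-1-en-1-yl trifluoromethanesulfonate | FC(F)(F)S(=O)(=O)OC1=C(C)C[C@H](O[Si](C)(C)C(C)(C)C)CC1(C)C | intermediate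
6 | methyl vinyl ketone (but-3-en-2-one) | CC(=O)C=C | starting material
7 | (3E)-4-[(4S)-4-(TBSO)-2,6,6-trimethylcyclohex-1-en-1-yl]but-3-en-2-one | CC(=O)/C=C/C1=C(C)C[C@H](O[Si](C)(C)C(C)(C)C)CC1(C)C | intermediate
8 | 1-[(2R,3S)-3-[(4S)-4-(TBSO)-2,6,6-trimethylcyclohex-1-en-1-yl]oxiran-2-yl]ethan-1-one | CC(=O)[C@@H]1O[C@H]1C2=C(C)C[C@H](O[Si](C)(C)C(C)(C)C)CC2(C)C | intermediate
9 | triethyl phosphonoacetate | CCOC(=O)CP(=O)(OCC)OCC | starting material
10 | sodium (diethoxyphosphoryl)(ethoxycarbonyl)methanide (not isolated) | [Na+].CCOC(=O)[CH-]P(=O)(OCC)OCC | intermediate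
11 | ethyl (2E)-3-[(2S,3S)-3-[(4S)-4-(TBSO)-2,6,6-trimethylcyclohex-1-en-1-yl]oxiran-2-yl]but-2-enoate | CCOC(=O)/C=C(\C)[C@@H]1O[C@H]1C2=C(C)C[C@H](O[Si](C)(C)C(C)(C)C)CC2(C)C | intermediate
12 | ethyl (2E)-3-[(2R,6R,7aR)-6-(TBSO)-4,4,7a-trimethyl-2,4,5,6,7,7a-hexahydro-1-benzofuran-2-yl]but-2-enoate | CCOC(=O)/C=C(\C)[C@H]1C=C2C(C)(C)C[C@@H](O[Si](C)(C)C(C)(C)C)C[C@@]2(C)O1 | intermediate
13 | (2E)-3-[(2R,6R,7aR)-6-(TBSO)-4,4,7a-trimethyl-2,4,5,6,7,7a-hexahydro-1-benzofuran-2-yl]but-2-en-1-ol | OC/C=C(\C)[C@H]1C=C2C(C)(C)C[C@@H](O[Si](C)(C)C(C)(C)C)C[C@@]2(C)O1 | intermediate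
14 | (2R,6R,7aR)-2-[(2E)-4-bromobut-2-en-2-yl]-6-(TBSO)-4,4,7a-trimethyl-2,4,5,6,7,7a-hexahydro-1-benzofuran (not isolated) | BrC/C=C(\C)[C@H]1C=C2C(C)(C)C[C@@H](O[Si](C)(C)C(C)(C)C)C[C@@]2(C)O1 | intermediate
15 | [(2E)-3-[(2R,6R,7aR)-6-(TBSO)-4,4,7a-trimethyl-2,4,5,6,7,7a-hexahydro-1-benzofuran-2-yl]but-2-en-1-yl]triphenylphosphonium bromide | c1ccccc1[P+](c1ccccc1)(c1ccccc1)C/C=C(\C)[C@H]1C=C2C(C)(C)C[C@@H](O[Si](C)(C)C(C)(C)C)C[C@@]2(C)O1.[Br-] | intermediate
16 | (2E,4E,6E)-2,7-dimethylocta-2,4,6-trienedial | O=C/C(C)=C/C=C/C=C(\C)C=O | starting material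
17 | ethyl (2E)-4-(diethoxyphosphoryl)-2-methylbut-2-enoate | CCOC(=O)/C(C)=C/CP(=O)(OCC)OCC | starting material
18 | sodium salt of the C4 carbanion of 17 (not isolated) | [Na+].CCOC(=O)/C(C)=C/[CH-]P(=O)(OCC)OCC | intermediate
19 | ethyl (2E,4E,6E,8E,10E)-2,6,11-trimethyl-12-oxododeca-2,4,6,8,10-pentaenoate | CCOC(=O)/C(C)=C/C=C/C(C)=C/C=C/C=C(\C)C=O | intermediate
20 | triphenylphosphonium ylide of 15, carbanion at C11 (not isolated) | c1ccccc1P(c1ccccc1)(c1ccccc1)=C/C=C(\C)[C@H]1C=C2C(C)(C)C[C@@H](O[Si](C)(C)C(C)(C)C)C[C@@]2(C)O1 | intermediate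
21 | ethyl (2E,4E,6E,8E,10E,12E,14E)-15-[(2R,6R,7aR)-6-(TBSO)-4,4,7a-trimethyl-2,4,5,6,7,7a-hexahydro-1-benzofuran-2-yl]-2,6,11-trimethylhexadeca-2,4,6,8,10,12,14-heptaenoate | CCOC(=O)/C(C)=C/C=C/C(C)=C/C=C/C=C(C)/C=C/C=C(\C)[C@H]1C=C2C(C)(C)C[C@@H](O[Si](C)(C)C(C)(C)C)C[C@@]2(C)O1 | intermediate
22 | ethyl (2E,4E,6E,8E,10E,12E,14E)-15-[(2R,6R,7aR)-6-hydroxy-4,4,7a-trimethyl-2,4,5,6,7,7a-hexahydro-1-benzofuran-2-yl]-2,6,11-trimethylhexadeca-2,4,6,8,10,12,14-heptaenoate | CCOC(=O)/C(C)=C/C=C/C(C)=C/C=C/C=C(C)/C=C/C=C(\C)[C@H]1C=C2C(C)(C)C[C@@H](O)C[C@@]2(C)O1 | intermediate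
23 | (2E,4E,6E,8E,10E,12E,14E)-15-[(2R,6R,7aR)-6-hydroxy-4,4,7a-trimethyl-2,4,5,6,7,7a-hexahydro-1-benzofuran-2-yl]-2,6,11-trimethylhexadeca-2,4,6,8,10,12,14-heptaen-1-ol | OC/C(C)=C/C=C/C(C)=C/C=C/C=C(C)/C=C/C=C(\C)[C@H]1C=C2C(C)(C)C[C@@H](O)C[C@@]2(C)O1 | intermediate
24 | (2E,4E,6E,8E,10E,12E,14E)-15-[(2R,6R,7aR)-6-hydroxy-4,4,7a-trimethyl-2,4,5,6,7,7a-hexahydro-1-benzofuran-2-yl]-2,6,11-trimethylhexadeca-2,4,6,8,10,12,14-heptaenal | C\C(C=O)=C/C=C/C(C)=C/C=C/C=C(C)/C=C/C=C(\C)[C@H]1C=C2C(C)(C)C[C@@H](O)C[C@@]2(C)O1 | target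

**Step count**

Total: 14 steps. Longest linear sequence: 13 steps (steps 1–9 and 11–14); step 10 is a one-step side branch.

**Steps most likely to fail**

**Step 7.** The ion pair may lose its stereochemical memory by rotation about C7–C8 before reclosure, which would erode the C5 configuration. The allyl cation may also divert to proton loss or a 1,2-shift, or the strained s-cis rotamer may be populated too little for turnover. The fallback is the classical 5,6-epoxide-to-furanoid isomerisation; it sets out from 7 and comes back at 12.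
- Horner–Wadsworth–Emmons reaction of 7 with 9 (NaH, THF) should give ethyl (2E,4E)-3-methyl-5-[(4S)-4-(TBSO)-2,6,6-trimethylcyclohex-1-en-1-yl]penta-2,4-dienoate F1.
- TBAF then frees the homoallylic alcohol, ethyl (2E,4E)-5-[(4S)-4-hydroxy-2,6,6-trimethylcyclohex-1-en-1-yl]-3-methylpenta-2,4-dienoate F2.
- Hydroxyl-directed epoxidation (VO(acac)2, t-BuOOH, CH2Cl2) should deliver oxygen to C5=C6 on the face of the hydroxyl, giving the syn-epoxide ethyl (2E,4E)-5-[(1S,4R,6R)-4-hydroxy-2,2,6-trimethyl-7-oxabicyclo[4.1.0]heptan-1-yl]-3-methylpenta-2,4-dienoate F3.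
- Catalytic HCl in CHCl3 should open C6–O to the dienyl cation and reclose the C5 oxygen on C8. This keeps the C5–O bond, and the syn relationship prevents the C3 hydroxyl from attacking C6 from the rear.
- The ring closure is unselective at C8, so it should give ethyl (2E)-3-[(2R,6R,7aR)-6-hydroxy-4,4,7a-trimethyl-2,4,5,6,7,7a-hexahydro-1-benzofuran-2-yl]but-2-enoate F4 together with its C8 epimer, ethyl (2E)-3-[(2S,6R,7aR)-6-hydroxy-4,4,7a-trimethyl-2,4,5,6,7,7a-hexahydro-1-benzofuran-2-yl]but-2-enoate F5, to be separated by chromatography.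
- Silylation of F4 (TBSCl, imidazole) returns to 12.

**Step 5.** Peroxide addition to the hindered C7 may be slow, and catalyst control over a substrate whose only stereocentre is remote may be incomplete or of the opposite sense. The fallback replaces nucleophilic epoxidation by a hydroxyl-directed electrophilic one; it sets out from 7 and comes back at 8.
- Corey–Bakshi–Shibata reduction of 7 ((R)-Me-CBS, catecholborane, toluene, −78 °C) should give (2S,3E)-4-[(4S)-4-(TBSO)-2,6,6-trimethylcyclohex-1-en-1-yl]but-3-en-2-ol F6.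
- Sharpless asymmetric epoxidation in the matched sense (Ti(O-i-Pr)4, L-(+)-DIPT, t-BuOOH, 4 Å MS, CH2Cl2, −20 °C) should epoxidise only the allylic C7=C8 bond, giving (1S)-1-[(2S,3S)-3-[(4S)-4-(TBSO)-2,6,6-trimethylcyclohex-1-en-1-yl]oxiran-2-yl]ethan-1-ol F7.
- Dess–Martin periodinane buffered with NaHCO3 oxidises F7 to 8.

**Step 11.** The allylic ylide carries carbanion character at C9, so vinylogous β-elimination could open the dihydrofuran at C8–O or erode the C8 configuration before the aldehyde is captured. The fallback reverses the polarity of the coupling; it sets out from 13 and 19 and comes back at 21.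
- MnO2 oxidises 13 to (2E)-3-[(2R,6R,7aR)-6-(TBSO)-4,4,7a-trimethyl-2,4,5,6,7,7a-hexahydro-1-benzofuran-2-yl]but-2-enal F8.
- NaBH4 (EtOH, 0 °C) reduces the aldehyde of 19 to ethyl (2E,4E,6E,8E,10E)-12-hydroxy-2,6,11-trimethyldodeca-2,4,6,8,10-pentaenoate F9.
- PPh3·HBr (MeOH/CH2Cl2), harmless here because no furanoid is present, converts F9 into [(2E,4E,6E,8E,10E)-12-ethoxy-2,7,11-trimethyl-12-oxododeca-2,4,6,8,10-pentaen-1-yl]triphenylphosphonium bromide F10.
- Wittig reaction of the ester-stabilised, weakly basic ylide of F10 with F8 (NaOEt, EtOH/CH2Cl2, then thermal equilibration) should give 21.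

**Further compounds**

F1 | step 7 | ethyl (2E,4E)-3-methyl-5-[(4S)-4-(TBSO)-2,6,6-trimethylcyclohex-1-en-1-yl]penta-2,4-dienoate | CCOC(=O)/C=C(C)/C=C/C1=C(C)C[C@H](O[Si](C)(C)C(C)(C)C)CC1(C)C
F2 | step 7 | ethyl (2E,4E)-5-[(4S)-4-hydroxy-2,6,6-trimethylcyclohex-1-en-1-yl]-3-methylpenta-2,4-dienoate | CCOC(=O)/C=C(C)/C=C/C1=C(C)C[C@H](O)CC1(C)C
F3 | step 7 | ethyl (2E,4E)-5-[(1S,4R,6R)-4-hydroxy-2,2,6-trimethyl-7-oxabicyclo[4.1.0]heptan-1-yl]-3-methylpenta-2,4-dienoate | CCOC(=O)/C=C(C)/C=C/[C@@]12O[C@]1(C)C[C@H](O)CC2(C)C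
F4 | step 7 | ethyl (2E)-3-[(2R,6R,7aR)-6-hydroxy-4,4,7a-trimethyl-2,4,5,6,7,7a-hexahydro-1-benzofuran-2-yl]but-2-enoate | CCOC(=O)/C=C(\C)[C@H]1C=C2C(C)(C)C[C@@H](O)C[C@@]2(C)O1
F5 | step 7 | ethyl (2E)-3-[(2S,6R,7aR)-6-hydroxy-4,4,7a-trimethyl-2,4,5,6,7,7a-hexahydro-1-benzofuran-2-yl]but-2-enoate | CCOC(=O)/C=C(\C)[C@@H]1C=C2C(C)(C)C[C@@H](O)C[C@@]2(C)O1
F6 | step 5 | (2S,3E)-4-[(4S)-4-(TBSO)-2,6,6-trimethylcyclohex-1-en-1-yl]but-3-en-2-ol | C[C@H](O)/C=C/C1=C(C)C[C@H](O[Si](C)(C)C(C)(C)C)CC1(C)C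
F7 | step 5 | (1S)-1-[(2S,3S)-3-[(4S)-4-(TBSO)-2,6,6-trimethylcyclohex-1-en-1-yl]oxiran-2-yl]ethan-1-ol | C[C@H](O)[C@@H]1O[C@H]1C2=C(C)C[C@H](O[Si](C)(C)C(C)(C)C)CC2(C)C
F8 | step 11 | (2E)-3-[(2R,6R,7aR)-6-(TBSO)-4,4,7a-trimethyl-2,4,5,6,7,7a-hexahydro-1-benzofuran-2-yl]but-2-enal | O=C/C=C(\C)[C@H]1C=C2C(C)(C)C[C@@H](O[Si](C)(C)C(C)(C)C)C[C@@]2(C)O1
F9 | step 11 | ethyl (2E,4E,6E,8E,10E)-12-hydroxy-2,6,11-trimethyldodeca-2,4,6,8,10-pentaenoate | CCOC(=O)/C(C)=C/C=C/C(C)=C/C=C/C=C(\C)CO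
F10 | step 11 | [(2E,4E,6E,8E,10E)-12-ethoxy-2,7,11-trimethyl-12-oxododeca-2,4,6,8,10-pentaen-1-yl]triphenylphosphonium bromide | CCOC(=O)/C(C)=C/C=C/C(C)=C/C=C/C=C(\C)C[P+](c1ccccc1)(c1ccccc1)c1ccccc1.[Br-]
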